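## Retrosynthetic overview

1. Target ⇐ acidic removal of four MOM ethers and one TBS ether from the fully protected chalcone. No ring is formed anywhere in the route; all four benzene rings are bought.
2. Protected chalcone ⇐ ring A aryl iodide + CO + styrene by palladium-catalysed carbonylative Heck coupling, which makes the ring A C1'–C(=O) and C(=O)–Cα bonds. The strategy rests on ring A: before acylation its two free CH carbons (C1' and C5', each between an OMOM-bearing carbon and the OMe-bearing C6') are interchanged by rotation about the C7–C3' bond, so a single iodination marks exactly the carbon that carries the enone carbonyl.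
3. Ring A aryl iodide ⇐ NIS iodination ⇐ E-selective cross-metathesis (C5=C6) of an (R)-3,3-diarylpropene with an (R)-homoallylic silyl ether.
4. (R)-3,3-Diarylpropene ⇐ copper-catalysed enantioselective SN2' arylation of a 4-(methoxymethoxy)cinnamyl phosphate by the ortho-metalated ring A bis-MOM ether (C7–ring A bond, C7 stereocentre). Homoallylic ether ⇐ Keck allylation of a 3-arylpropanal (C3 stereocentre).

Key step: step 12

Remark on numbering and abbreviations: chain atoms are C1–C7 from the saturated 4-hydroxyphenyl end (C3 carbinol, C5=C6 alkene, C7 diaryl methine); ring A atoms are C1'–C6' with C1' the acyl carbon. MOM = methoxymethyl, TBS = tert-butyldimethylsilyl, NIS = N-iodosuccinimide, NHC = N-heterocyclic carbene.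

Assumption: the sense of induction of the chiral carbene–copper catalyst in step 5 is not predicted here; the ligand enantiomer that delivers the (R)-configured diarylpropene is used, to be confirmed on that compound.

## Route

Step 1
Reactants: 1 5-methoxyresorcinol
Product: 2 1-methoxy-3,5-bis(methoxymethoxy)benzene
Conditions: MOMCl, i-Pr2NEt, CH2Cl2, 0 °C to rt
Reagents that add atoms: chloromethyl methyl ether (MOMCl), COCCl
Why: Williamson-type O-alkylation of both phenols with the α-chloro ether gives the bis-MOM ether, whose acetal oxygens later direct lithiation to the carbon between them.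

Step 2
Reactants: 3 methyl (E)-3-(4-hydroxyphenyl)prop-2-enoate
Product: 4 methyl (E)-3-[4-(methoxymethoxy)phenyl]prop-2-enoate
Conditions: MOMCl, i-Pr2NEt, CH2Cl2, 0 °C to rt
Reagents that add atoms: chloromethyl methyl ether (MOMCl), COCCl
Why: Williamson-type MOM protection masks the phenol, which would otherwise quench the hydride and organometallic reagents of the following steps.

Step 3
Reactants: 4 methyl (E)-3-[4-(methoxymethoxy)phenyl]prop-2-enoate
Product: 5 (E)-3-[4-(methoxymethoxy)phenyl]prop-2-en-1-ol
Conditions: i-Bu2AlH (DIBAL-H, 2.3 equiv), CH2Cl2, −78 to 0 °C; aq. Rochelle salt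
Reagents that add atoms: none
Why: 1,2-Reduction of the conjugated ester by the aluminium hydride should give the E-allylic alcohol without touching the alkene or the MOM acetal.

Step 4
Reactants: 5 (E)-3-[4-(methoxymethoxy)phenyl]prop-2-en-1-ol
Product: 6 diethyl (E)-3-[4-(methoxymethoxy)phenyl]prop-2-en-1-yl phosphate
Conditions: ClP(O)(OEt)2, NEt3, DMAP (cat.), CH2Cl2, 0 °C
Reagents that add atoms: diethyl chlorophosphate, CCOP(=O)(Cl)OCC
Why: Phosphorylation of the primary allylic alcohol installs the leaving group for copper-catalysed allylic substitution, and the basic medium keeps the acid-sensitive p-alkoxycinnamyl system from ionising.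

Step 5
Reactants: 2 1-methoxy-3,5-bis(methoxymethoxy)benzene; 6 diethyl (E)-3-[4-(methoxymethoxy)phenyl]prop-2-en-1-yl phosphate
Product: 9 (R)-5-methoxy-1,3-bis(methoxymethoxy)-2-{1-[4-(methoxymethoxy)phenyl]prop-2-en-1-yl}benzene, via aryllithium 7 (not isolated), via diethyl(aryl)aluminium 8 (not isolated)
Conditions: n-BuLi, THF, 0 °C; Et2AlCl, −78 °C to rt; then 6, CuCl2·2H2O (3 mol%), chiral sulfonate-bearing imidazolinium salt (NHC precursor, 3 mol%), THF, −30 °C
Reagents that add atoms: none
Why: Directed ortho-metalation between the two MOM ethers, transmetalation to aluminium and copper–NHC-catalysed enantioselective allylic substitution in the SN2' mode should form the C7–ring A bond at the aryl-bearing alkene carbon of 6, the chiral carbene on copper selecting the alkene face so that C7 is set as R.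

Step 6
Reactants: 10 methyl 3-(4-hydroxyphenyl)propanoate
Product: 11 methyl 3-[4-(methoxymethoxy)phenyl]propanoate
Conditions: MOMCl, i-Pr2NEt, CH2Cl2, 0 °C to rt
Reagents that add atoms: chloromethyl methyl ether (MOMCl), COCCl
Why: Williamson-type MOM protection of the phenol, chosen so that all phenol protecting groups fall in the same final operation.

Step 7
Reactants: 11 methyl 3-[4-(methoxymethoxy)phenyl]propanoate
Product: 12 3-[4-(methoxymethoxy)phenyl]propanal
Conditions: i-Bu2AlH (DIBAL-H, 1.1 equiv), CH2Cl2, −78 °C; MeOH, aq. Rochelle salt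
Reagents that add atoms: none
Why: Partial reduction of the methyl ester stops at the aldehyde because the tetrahedral aluminium hemiacetal persists at −78 °C until work-up.

Step 8
Reactants: 12 3-[4-(methoxymethoxy)phenyl]propanal
Product: 13 (R)-1-[4-(methoxymethoxy)phenyl]hex-5-en-3-ol
Conditions: allylSnBu3, (S)-BINOL (10 mol%), Ti(OiPr)4 (10 mol%), 4 Å MS, CH2Cl2, −20 °C; aq. NaHCO3
Reagents that add atoms: allyltributylstannane, C=CC[Sn](CCCC)(CCCC)CCCC
Why: Keck asymmetric allylation, in which the (S)-BINOL–titanium Lewis acid activates the aldehyde and exposes its Si face to the allylstannane, which for this unbranched aliphatic aldehyde sets C3 as R.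

Step 9
Reactants: 13 (R)-1-[4-(methoxymethoxy)phenyl]hex-5-en-3-ol
Product: 14 (R)-tert-butyl({1-[4-(methoxymethoxy)phenyl]hex-5-en-3-yl}oxy)dimethylsilane
Conditions: TBSCl, imidazole, DMF, rt
Reagents that add atoms: tert-butyldimethylsilyl chloride (TBSCl), CC(C)(C)[Si](C)(C)Cl
Why: Imidazole-promoted silylation protects the C3 hydroxyl, which would otherwise be iodoetherified in step 11 or acylated by the aroylpalladium in step 12.

Step 10
Reactants: 9 (R)-5-methoxy-1,3-bis(methoxymethoxy)-2-{1-[4-(methoxymethoxy)phenyl]prop-2-en-1-yl}benzene; 14 (R)-tert-butyl({1-[4-(methoxymethoxy)phenyl]hex-5-en-3-yl}oxy)dimethylsilane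
Product: 15 2-{(1R,2E,5R)-5-[(tert-butyldimethylsilyl)oxy]-1,7-bis[4-(methoxymethoxy)phenyl]hept-2-en-1-yl}-5-methoxy-1,3-bis(methoxymethoxy)benzene
Conditions: 14 (2.5 equiv), second-generation Hoveyda–Grubbs catalyst (5 mol%), 1,4-benzoquinone (10 mol%), CH2Cl2, 40 °C
Reagents that add atoms: none
Why: Olefin cross-metathesis between the slowly dimerising, allylically branched alkene 9 and an excess of the fast-reacting homoallylic ether 14 should form C5=C6 with loss of ethylene, E by thermodynamic control, while benzoquinone quenches ruthenium hydrides that could move the double bond into conjugation and erase C7.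

Step 11
Reactants: 15 2-{(1R,2E,5R)-5-[(tert-butyldimethylsilyl)oxy]-1,7-bis[4-(methoxymethoxy)phenyl]hept-2-en-1-yl}-5-methoxy-1,3-bis(methoxymethoxy)benzene
Product: 16 2-{(1R,2E,5R)-5-[(tert-butyldimethylsilyl)oxy]-1,7-bis[4-(methoxymethoxy)phenyl]hept-2-en-1-yl}-4-iodo-5-methoxy-1,3-bis(methoxymethoxy)benzene
Conditions: NIS (1.05 equiv), MeCN, 0 °C, dark
Reagents that add atoms: N-iodosuccinimide (NIS), O=C1CCC(=O)N1I
Why: Electrophilic aromatic iodination should go to the trioxygenated ring A, by far the most electron-rich arene, whose two free positions are equivalent, so one equivalent of NIS without added acid gives one iodide and leaves the MOM and TBS groups intact.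

Step 12
Reactants: 16 2-{(1R,2E,5R)-5-[(tert-butyldimethylsilyl)oxy]-1,7-bis[4-(methoxymethoxy)phenyl]hept-2-en-1-yl}-4-iodo-5-methoxy-1,3-bis(methoxymethoxy)benzene; 17 carbon monoxide; 18 styrene
Product: 19 (E)-1-[3-{(1R,2E,5R)-5-[(tert-butyldimethylsilyl)oxy]-1,7-bis[4-(methoxymethoxy)phenyl]hept-2-en-1-yl}-6-methoxy-2,4-bis(methoxymethoxy)phenyl]-3-phenylprop-2-en-1-one
Conditions: CO (10 bar), styrene (3 equiv), Pd(OAc)2 (5 mol%), di(1-adamantyl)-n-butylphosphine (10 mol%), NEt3, 1,4-dioxane, 100 °C
Reagents that add atoms: none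
Why: Pd(OAc)2 is reduced in the flask to zerovalent palladium, which adds to the carbon–iodine bond of 16; the resulting divalent arylpalladium iodide inserts CO, the aroylpalladium adds across styrene with the acyl group on the terminal carbon, and β-hydride elimination releases the enone while NEt3 takes up HI and returns zerovalent palladium. The closest known reaction type is the palladium-catalysed carbonylative Heck coupling of aryl iodides with styrenes to chalcones under CO pressure with bulky electron-rich phosphines. No ring is closed and no stereocentre is created; the E geometry of the new C=C follows from syn insertion and syn β-hydride elimination through the less crowded rotamer. Carbonylative over direct coupling is needed and is secured by the CO pressure and by the two ortho oxygen substituents, which slow alkene insertion into the aryl–palladium bond far more than CO insertion. Styrene over the internal C5=C6 alkene is needed and is secured by the terminal, conjugated and unhindered double bond of styrene used in excess, the chain alkene being 1,2-disubstituted, next to the C7 methine and unable to reach the metal intramolecularly because C7 sits meta to the iodinated carbon. The site of acylation was fixed in step 11, and C7 and C3 are not at risk because the medium is neutral to weakly basic, the C3 oxygen is silylated and the excess styrene intercepts palladium hydride before it can move the C5=C6 bond toward C7.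

Step 13
Reactants: 19 fully protected target
Product: 20 (E)-1-{2,4-dihydroxy-3-[(1R,2E,5R)-5-hydroxy-1,7-bis(4-hydroxyphenyl)hept-2-en-1-yl]-6-methoxyphenyl}-3-phenylprop-2-en-1-one
Conditions: HCl (ca. 2 M in MeOH), THF, 0 °C to rt, monitored and stopped at full conversion
Reagents that add atoms: none
Why: Acid-catalysed methanolysis should cleave the four MOM acetals and the TBS ether in one operation, and at room temperature the 2'-hydroxychalcone is expected to resist closure to the flavanone and the C7–ring A bond to resist ionisation, as is usual for MOM-protected 2'-hydroxy-6'-methoxychalcones.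

## Compound list

1 | 5-methoxyresorcinol | COc1cc(O)cc(O)c1 | starting material
2 | 1-methoxy-3,5-bis(methoxymethoxy)benzene | COCOc1cc(OC)cc(OCOC)c1 | intermediate
3 | methyl (E)-3-(4-hydroxyphenyl)prop-2-enoate | COC(=O)/C=C/c1ccc(O)cc1 | starting material
4 | methyl (E)-3-[4-(methoxymethoxy)phenyl]prop-2-enoate | COC(=O)/C=C/c1ccc(OCOC)cc1 | intermediate
5 | (E)-3-[4-(methoxymethoxy)phenyl]prop-2-en-1-ol | OC/C=C/c1ccc(OCOC)cc1 | intermediate
6 | diethyl (E)-3-[4-(methoxymethoxy)phenyl]prop-2-en-1-yl phosphate | CCOP(=O)(OCC)OC/C=C/c1ccc(OCOC)cc1 | intermediate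
7 | [4-methoxy-2,6-bis(methoxymethoxy)phenyl]lithium | [Li]c1c(OCOC)cc(OC)cc1OCOC | intermediate
8 | diethyl[4-methoxy-2,6-bis(methoxymethoxy)phenyl]aluminium | CC[Al](CC)c1c(OCOC)cc(OC)cc1OCOC | intermediate
9 | (R)-5-methoxy-1,3-bis(methoxymethoxy)-2-{1-[4-(methoxymethoxy)phenyl]prop-2-en-1-yl}benzene | COc1cc(OCOC)c([C@H](C=C)c2ccc(OCOC)cc2)c(OCOC)c1 | intermediate
10 | methyl 3-(4-hydroxyphenyl)propanoate | COC(=O)CCc1ccc(O)cc1 | starting material
11 | methyl 3-[4-(methoxymethoxy)phenyl]propanoate | COC(=O)CCc1ccc(OCOC)cc1 | intermediate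
12 | 3-[4-(methoxymethoxy)phenyl]propanal | O=CCCc1ccc(OCOC)cc1 | intermediate
13 | (R)-1-[4-(methoxymethoxy)phenyl]hex-5-en-3-ol | C=CC[C@H](O)CCc1ccc(OCOC)cc1 | intermediate
14 | (R)-tert-butyl({1-[4-(methoxymethoxy)phenyl]hex-5-en-3-yl}oxy)dimethylsilane | C=CC[C@H](O[Si](C)(C)C(C)(C)C)CCc1ccc(OCOC)cc1 | intermediate
15 | 2-{(1R,2E,5R)-5-[(tert-butyldimethylsilyl)oxy]-1,7-bis[4-(methoxymethoxy)phenyl]hept-2-en-1-yl}-5-methoxy-1,3-bis(methoxymethoxy)benzene | COc1cc(OCOC)c([C@H](/C=C/C[C@H](O[Si](C)(C)C(C)(C)C)CCc2ccc(OCOC)cc2)c2ccc(OCOC)cc2)c(OCOC)c1 | intermediate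
16 | 2-{(1R,2E,5R)-5-[(tert-butyldimethylsilyl)oxy]-1,7-bis[4-(methoxymethoxy)phenyl]hept-2-en-1-yl}-4-iodo-5-methoxy-1,3-bis(methoxymethoxy)benzene | COc1cc(OCOC)c([C@H](/C=C/C[C@H](O[Si](C)(C)C(C)(C)C)CCc2ccc(OCOC)cc2)c2ccc(OCOC)cc2)c(OCOC)c1I | intermediate
17 | carbon monoxide | [C-]#[O+] | starting material
18 | styrene | C=Cc1ccccc1 | starting material
19 | (E)-1-[3-{(1R,2E,5R)-5-[(tert-butyldimethylsilyl)oxy]-1,7-bis[4-(methoxymethoxy)phenyl]hept-2-en-1-yl}-6-methoxy-2,4-bis(methoxymethoxy)phenyl]-3-phenylprop-2-en-1-one | COc1cc(OCOC)c([C@H](/C=C/C[C@H](O[Si](C)(C)C(C)(C)C)CCc2ccc(OCOC)cc2)c2ccc(OCOC)cc2)c(OCOC)c1C(=O)/C=C/c1ccccc1 | intermediate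
20 | (E)-1-{2,4-dihydroxy-3-[(1R,2E,5R)-5-hydroxy-1,7-bis(4-hydroxyphenyl)hept-2-en-1-yl]-6-methoxyphenyl}-3-phenylprop-2-en-1-one | COc1cc(O)c([C@H](/C=C/C[C@H](O)CCc2ccc(O)cc2)c2ccc(O)cc2)c(O)c1C(=O)/C=C/c1ccccc1 | target

## Step count and risks

Total step count: 13. Longest linear sequence: 8 steps (steps 2, 3, 4, 5, 10, 11, 12, 13 from compound 3; equally steps 6, 7, 8, 9, 10, 11, 12, 13 from compound 10).

The three steps most likely to fail:

**Step 12 (carbonylative Heck coupling).** Styrene insertion into the crowded, di-ortho-substituted aroylpalladium may be slow. Reduction of the carbon–iodine bond, direct arylation of styrene, or palladium hydride-induced migration of the C5=C6 double bond toward C7 could then take over.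
Fallback, from 16 back to 19: iodine–magnesium exchange on 16 with i-PrMgCl·LiCl (THF, −15 to 0 °C) should give the arylmagnesium chloride F1. Addition of (E)-cinnamaldehyde at −40 °C would give the secondary allylic alcohol F2 as a mixture of carbinol epimers. Oxidation of the crude alcohol with MnO2 in CH2Cl2 at rt returns the route at 19. No carbon monoxide, no palladium hydride and no heating are involved, so C7 and the C5=C6 alkene are not exposed.

**Step 5 (copper-catalysed enantioselective allylic arylation).** Transfer of the di-ortho-substituted aryl group from aluminium to copper may be slow, and the Lewis acidic aluminium may ionise the p-alkoxycinnamyl phosphate. This would show as low conversion, ethyl transfer, linear product or eroded enantioselectivity.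
Fallback, from 2 and 14 back to 15 (it replaces steps 2–5 and 10) by stereospecific chirality transfer instead of catalyst control:
- Commercial (E)-4-(4-hydroxyphenyl)but-3-en-2-one F3 is protected (MOMCl, i-Pr2NEt) to the MOM ether F4.
- Corey–Bakshi–Shibata reduction with (R)-2-methyl-CBS-oxazaborolidine and BH3·SMe2 should give the (S)-allylic alcohol F5.
- Esterification with picolinic acid (DCC, DMAP) gives the (S)-picolinate F6.
- Compound 2 is lithiated as in step 5 to 7 and transmetalated with MgBr2·OEt2 to the arylmagnesium bromide F7.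
- F7 with CuBr·SMe2 in THF at 0 °C should displace the picolinate of F6 in the anti-SN2' mode, through the conformer with the carbinol hydrogen in the alkene plane, to give the (R,E)-1,1-diarylbut-2-ene F8.
- Cross-metathesis of F8 with 14 under the conditions of step 10 (propene lost instead of ethylene) returns the route at 15.

**Step 10 (cross-metathesis).** Productive metathesis at the crowded allylic methine of 9 may be slow while 14 homodimerises. Ruthenium hydride-induced migration of the terminal double bond of 9 into conjugation would erase C7.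
Fallback, from 9 and 14 back to 15 by Julia–Kocienski olefination:
- Lemieux–Johnson cleavage of 9 (OsO4 cat., NaIO4, 2,6-lutidine, dioxane–water) gives the diarylacetaldehyde F9, which is reduced at once with NaBH4 to the (R)-2,2-diarylethanol F10 before it can enolise.
- Mitsunobu reaction of F10 with 1-phenyl-1H-tetrazole-5-thiol (PPh3, DIAD, THF) gives the sulfide F11.
- Oxidation with H2O2 and (NH4)6Mo7O24 (cat.) in EtOH gives the sulfone F12.
- The same Lemieux–Johnson cleavage of 14 gives the (R)-β-silyloxy aldehyde F13.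
- KN(SiMe3)2 in DME at −60 °C, added to a mixture of F12 and F13, should form the E-configured C5=C6 bond and return the route at 15.

## Further compounds

F1 | step 12 | arylmagnesium chloride derived from 16 (magnesium in place of iodine) | COc1cc(OCOC)c([C@H](/C=C/C[C@H](O[Si](C)(C)C(C)(C)C)CCc2ccc(OCOC)cc2)c2ccc(OCOC)cc2)c(OCOC)c1[Mg]Cl
F2 | step 12 | (E)-1-[3-{(1R,2E,5R)-5-[(tert-butyldimethylsilyl)oxy]-1,7-bis[4-(methoxymethoxy)phenyl]hept-2-en-1-yl}-6-methoxy-2,4-bis(methoxymethoxy)phenyl]-3-phenylprop-2-en-1-ol, both carbinol epimers | COc1cc(OCOC)c([C@H](/C=C/C[C@H](O[Si](C)(C)C(C)(C)C)CCc2ccc(OCOC)cc2)c2ccc(OCOC)cc2)c(OCOC)c1C(O)/C=C/c1ccccc1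
F3 | step 5 | (E)-4-(4-hydroxyphenyl)but-3-en-2-one | CC(=O)/C=C/c1ccc(O)cc1
F4 | step 5 | (E)-4-[4-(methoxymethoxy)phenyl]but-3-en-2-one | CC(=O)/C=C/c1ccc(OCOC)cc1
F5 | step 5 | (S,E)-4-[4-(methoxymethoxy)phenyl]but-3-en-2-ol | C[C@H](O)/C=C/c1ccc(OCOC)cc1
F6 | step 5 | (S,E)-4-[4-(methoxymethoxy)phenyl]but-3-en-2-yl pyridine-2-carboxylate | C[C@H](OC(=O)c1ccccn1)/C=C/c1ccc(OCOC)cc1
F7 | step 5 | [4-methoxy-2,6-bis(methoxymethoxy)phenyl]magnesium bromide | Br[Mg]c1c(OCOC)cc(OC)cc1OCOC
F8 | step 5 | (R,E)-5-methoxy-1,3-bis(methoxymethoxy)-2-{1-[4-(methoxymethoxy)phenyl]but-2-en-1-yl}benzene | COc1cc(OCOC)c([C@H](/C=C/C)c2ccc(OCOC)cc2)c(OCOC)c1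
F9 | step 10 | (R)-2-[4-methoxy-2,6-bis(methoxymethoxy)phenyl]-2-[4-(methoxymethoxy)phenyl]acetaldehyde | COc1cc(OCOC)c([C@H](C=O)c2ccc(OCOC)cc2)c(OCOC)c1
F10 | step 10 | (R)-2-[4-methoxy-2,6-bis(methoxymethoxy)phenyl]-2-[4-(methoxymethoxy)phenyl]ethanol | COc1cc(OCOC)c([C@H](CO)c2ccc(OCOC)cc2)c(OCOC)c1
F11 | step 10 | (R)-5-({2-[4-methoxy-2,6-bis(methoxymethoxy)phenyl]-2-[4-(methoxymethoxy)phenyl]ethyl}sulfanyl)-1-phenyl-1H-tetrazole | COc1cc(OCOC)c([C@H](CSc2nnnn2-c2ccccc2)c2ccc(OCOC)cc2)c(OCOC)c1
F12 | step 10 | (R)-5-({2-[4-methoxy-2,6-bis(methoxymethoxy)phenyl]-2-[4-(methoxymethoxy)phenyl]ethyl}sulfonyl)-1-phenyl-1H-tetrazole | COc1cc(OCOC)c([C@H](CS(=O)(=O)c2nnnn2-c2ccccc2)c2ccc(OCOC)cc2)c(OCOC)c1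
F13 | step 10 | (R)-3-[(tert-butyldimethylsilyl)oxy]-5-[4-(methoxymethoxy)phenyl]pentanal | O=CC[C@H](O[Si](C)(C)C(C)(C)C)CCc1ccc(OCOC)cc1
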